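**Retrosynthetic overview**
- The target comes from hydrogenolysis of three O-benzyl groups; the axial C4 hydroxyl comes from equatorial hydride delivery to a 2,6-cis-tetrahydropyran-4-one.
- The pyranone (the only ring built) comes from 6-endo oxa-Michael closure of a (5S)-5-hydroxy-1,7-diarylhept-1-en-3-one, which gives the thermodynamic 2,6-cis ring.
- The enone comes from dehydration of the key intermolecular aldol adduct: the methyl carbon of a (4S)-4-silyloxy-6-arylhexan-2-one joins the carbonyl carbon of 3,4-bis(benzyloxy)-5-methoxybenzaldehyde.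
- The methyl ketone comes from Wacker oxidation of a silylated (S)-homoallylic alcohol, made by Brown allylation of a 3-arylpropanal from eugenol; this allylation sets the one reagent-controlled stereocentre.
- The aldehyde partner comes from 5-hydroxyvanillin by double O-benzylation.

Assumption: 5-hydroxyvanillin is bought as such; the allylation gives about 92–96 % ee, and if chiral HPLC shows it is needed the material is brought to a single enantiomer by recrystallisation at the pyranone stage.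

**Route**

Step 1
Reactants: 1 eugenol
Product: 2 4-allyl-1-(benzyloxy)-2-methoxybenzene
Conditions: BnBr, K2CO3, acetone, reflux
Reagents that add atoms: benzyl bromide, BrCc1ccccc1
Why: Williamson ether synthesis on the phenoxide gives a benzyl ether that survives every step until the final hydrogenolysis.

Step 2
Reactants: 2 4-allyl-1-(benzyloxy)-2-methoxybenzene
Product: 4 3-[4-(benzyloxy)-3-methoxyphenyl]propan-1-ol, via alkylborane 3 (not isolated)
Conditions: 9-BBN, THF, 0 °C to rt; then NaOH, H2O2, 0 °C to rt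
Reagents that add atoms: hydrogen peroxide, OO
Why: Anti-Markovnikov hydroboration–oxidation with the bulky 9-BBN places boron, then oxygen, on the terminal carbon with very high regioselectivity.

Step 3
Reactants: 4 3-[4-(benzyloxy)-3-methoxyphenyl]propan-1-ol
Product: 5 3-[4-(benzyloxy)-3-methoxyphenyl]propanal
Conditions: TEMPO (10 mol %), PhI(OAc)2, CH2Cl2, rt
Reagents that add atoms: none
Why: TEMPO-catalysed oxoammonium oxidation of a primary alcohol stops cleanly at the aldehyde and leaves the electron-rich arene alone.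

Step 4
Reactants: 5 3-[4-(benzyloxy)-3-methoxyphenyl]propanal
Product: 7 (S)-1-[4-(benzyloxy)-3-methoxyphenyl]hex-5-en-3-ol, via borinate ester 6 (not isolated)
Conditions: (+)-Ipc2BOMe [from (−)-α-pinene], CH2=CHCH2MgBr, Et2O, 0 °C to rt; then 5, −78 °C; then NaOH, H2O2, rt
Reagents that add atoms: allylmagnesium bromide, C=CC[Mg]Br (its allyl group is passed on through B-allyldiisopinocampheylborane, C=CCB([C@H]1C[C@H]2C[C@@H]([C@@H]1C)C2(C)C)[C@H]1C[C@H]2C[C@@H]([C@@H]1C)C2(C)C, formed in the flask from (+)-Ipc2BOMe, COB([C@H]1C[C@H]2C[C@@H]([C@@H]1C)C2(C)C)[C@H]1C[C@H]2C[C@@H]([C@@H]1C)C2(C)C)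
Why: Brown asymmetric allylboration through a chair Zimmerman–Traxler transition state, in which the reagent built from (−)-α-pinene attacks the re face of the unbranched aldehyde and sets the (S)-carbinol that becomes C6 of the ring.

Step 5
Reactants: 7 (S)-1-[4-(benzyloxy)-3-methoxyphenyl]hex-5-en-3-ol
Product: 8 (S)-{1-[4-(benzyloxy)-3-methoxyphenyl]hex-5-en-3-yl}oxy(tert-butyl)dimethylsilane
Conditions: TBSCl, imidazole, DMF, rt
Reagents that add atoms: tert-butyldimethylsilyl chloride, CC(C)(C)[Si](C)(C)Cl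
Why: Standard silylation masks the carbinol for the enolate and elimination chemistry ahead without touching the stereocentre.

Step 6
Reactants: 8 (S)-{1-[4-(benzyloxy)-3-methoxyphenyl]hex-5-en-3-yl}oxy(tert-butyl)dimethylsilane
Product: 9 (S)-6-[4-(benzyloxy)-3-methoxyphenyl]-4-[(tert-butyldimethylsilyl)oxy]hexan-2-one
Conditions: PdCl2 (10 mol %), CuCl (1 equiv), O2 (1 atm), DMF/H2O 7:1, rt
Reagents that add atoms: water, O
Why: Tsuji–Wacker oxidation, in which Markovnikov attack of water on the palladium-bound terminal alkene gives the methyl ketone while silyl ether, benzyl ether and stereocentre stay intact.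

Step 7
Reactants: 10 5-hydroxyvanillin (3,4-dihydroxy-5-methoxybenzaldehyde)
Product: 11 3,4-bis(benzyloxy)-5-methoxybenzaldehyde
Conditions: BnBr (2.4 equiv), K2CO3, DMF, 60 °C, under N2
Reagents that add atoms: benzyl bromide, BrCc1ccccc1
Why: Double Williamson etherification of the catechol gives a non-enolisable, base-stable aldol acceptor.

Step 8
Reactants: 9 (S)-6-[4-(benzyloxy)-3-methoxyphenyl]-4-[(tert-butyldimethylsilyl)oxy]hexan-2-one; 11 3,4-bis(benzyloxy)-5-methoxybenzaldehyde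
Product: 13 (5S)-1-[3,4-bis(benzyloxy)-5-methoxyphenyl]-7-[4-(benzyloxy)-3-methoxyphenyl]-5-[(tert-butyldimethylsilyl)oxy]-1-hydroxyheptan-3-one (both C1 epimers), via lithium enolate 12 (not isolated)
Conditions: LiN(iPr)2 (1.1 equiv), THF, −78 °C; then 11, −78 °C; aq NH4Cl at −78 °C
Reagents that add atoms: none
Why: Crossed aldol addition, in which kinetic deprotonation occurs at the methyl group and the enolate adds to the non-enolisable aldehyde; the new C1 carbinol forms as an epimer mixture that is erased in step 9.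

Step 9
Reactants: 13 (5S)-1-[3,4-bis(benzyloxy)-5-methoxyphenyl]-7-[4-(benzyloxy)-3-methoxyphenyl]-5-[(tert-butyldimethylsilyl)oxy]-1-hydroxyheptan-3-one
Product: 15 (S,E)-1-[3,4-bis(benzyloxy)-5-methoxyphenyl]-7-[4-(benzyloxy)-3-methoxyphenyl]-5-[(tert-butyldimethylsilyl)oxy]hept-1-en-3-one, via benzylic mesylate 14 (not isolated)
Conditions: MsCl, Et3N (4 equiv), CH2Cl2, 0 °C to rt
Reagents that add atoms: none
Why: Mesylation of the benzylic β-hydroxy ketone is followed by E1cB elimination, which gives the conjugated (E)-enone from both epimers.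

Step 10
Reactants: 15 (S,E)-1-[3,4-bis(benzyloxy)-5-methoxyphenyl]-7-[4-(benzyloxy)-3-methoxyphenyl]-5-[(tert-butyldimethylsilyl)oxy]hept-1-en-3-one
Product: 16 (S,E)-1-[3,4-bis(benzyloxy)-5-methoxyphenyl]-7-[4-(benzyloxy)-3-methoxyphenyl]-5-hydroxyhept-1-en-3-one
Conditions: HF·pyridine, pyridine, THF, 0 °C to rt
Reagents that add atoms: none
Why: Buffered fluoride desilylation cleaves only the Si–O bond, so benzyl ethers, enone and the C5 stereocentre are unchanged (any 17 already formed is carried forward).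

Step 11
Reactants: 16 (S,E)-1-[3,4-bis(benzyloxy)-5-methoxyphenyl]-7-[4-(benzyloxy)-3-methoxyphenyl]-5-hydroxyhept-1-en-3-one
Product: 17 (2S,6S)-2-[3,4-bis(benzyloxy)-5-methoxyphenyl]-6-{2-[4-(benzyloxy)-3-methoxyphenyl]ethyl}tetrahydro-4H-pyran-4-one
Conditions: Amberlyst-15, CH2Cl2, rt
Reagents that add atoms: none
Why: Acid-catalysed 6-endo-trig intramolecular oxa-Michael addition is reversible, so the new benzylic centre settles as (2S) in the thermodynamic 2,6-cis chair with both substituents equatorial.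

Step 12
Reactants: 17 (2S,6S)-2-[3,4-bis(benzyloxy)-5-methoxyphenyl]-6-{2-[4-(benzyloxy)-3-methoxyphenyl]ethyl}tetrahydro-4H-pyran-4-one
Product: 18 (2S,4S,6S)-2-[3,4-bis(benzyloxy)-5-methoxyphenyl]-6-{2-[4-(benzyloxy)-3-methoxyphenyl]ethyl}tetrahydro-2H-pyran-4-ol
Conditions: Li[HB(sec-Bu)3] (L-Selectride), THF, −78 °C; then NaOH, H2O2, 0 °C
Reagents that add atoms: none
Why: Diastereoselective ketone reduction, in which the bulky hydride attacks the 2,6-cis pyranone from the equatorial direction and gives the axial (4S) alcohol trans to both ring substituents.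

Step 13
Reactants: 18 (2S,4S,6S)-2-[3,4-bis(benzyloxy)-5-methoxyphenyl]-6-{2-[4-(benzyloxy)-3-methoxyphenyl]ethyl}tetrahydro-2H-pyran-4-ol
Product: 19 (2S,4S,6S)-2-(3,4-dihydroxy-5-methoxyphenyl)-6-[2-(4-hydroxy-3-methoxyphenyl)ethyl]tetrahydro-2H-pyran-4-ol
Conditions: H2 (1 atm), Pd/C (10 %), EtOAc, rt, stopped after uptake of 3 equiv
Reagents that add atoms: none
Why: Catalytic hydrogenolysis cleaves the three aryl benzyl ethers much faster than the cyclic benzylic C–O bond of the ring, and no stereocentre is touched.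

**Compound list**

1 | eugenol (4-allyl-2-methoxyphenol) | COc1cc(CC=C)ccc1O | starting material
2 | 4-allyl-1-(benzyloxy)-2-methoxybenzene | COc1cc(CC=C)ccc1OCc1ccccc1 | intermediate
3 | 9-{3-[4-(benzyloxy)-3-methoxyphenyl]propyl}-9-borabicyclo[3.3.1]nonane; not isolated | COc1cc(CCCB2C3CCCC2CCC3)ccc1OCc1ccccc1 | intermediate
4 | 3-[4-(benzyloxy)-3-methoxyphenyl]propan-1-ol | COc1cc(CCCO)ccc1OCc1ccccc1 | intermediate
5 | 3-[4-(benzyloxy)-3-methoxyphenyl]propanal | COc1cc(CCC=O)ccc1OCc1ccccc1 | intermediate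
6 | (S)-1-[4-(benzyloxy)-3-methoxyphenyl]hex-5-en-3-yl diisopinocampheylborinate; not isolated | COc1cc(CC[C@H](OB([C@H]2C[C@H]3C[C@@H]([C@@H]2C)C3(C)C)[C@H]2C[C@H]3C[C@@H]([C@@H]2C)C3(C)C)CC=C)ccc1OCc1ccccc1 | intermediate
7 | (S)-1-[4-(benzyloxy)-3-methoxyphenyl]hex-5-en-3-ol | COc1cc(CC[C@H](O)CC=C)ccc1OCc1ccccc1 | intermediate
8 | (S)-{1-[4-(benzyloxy)-3-methoxyphenyl]hex-5-en-3-yl}oxy(tert-butyl)dimethylsilane | COc1cc(CC[C@H](O[Si](C)(C)C(C)(C)C)CC=C)ccc1OCc1ccccc1 | intermediate
9 | (S)-6-[4-(benzyloxy)-3-methoxyphenyl]-4-[(tert-butyldimethylsilyl)oxy]hexan-2-one | COc1cc(CC[C@H](O[Si](C)(C)C(C)(C)C)CC(C)=O)ccc1OCc1ccccc1 | intermediate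
10 | 5-hydroxyvanillin (3,4-dihydroxy-5-methoxybenzaldehyde) | COc1cc(C=O)cc(O)c1O | starting material
11 | 3,4-bis(benzyloxy)-5-methoxybenzaldehyde | COc1cc(C=O)cc(OCc2ccccc2)c1OCc1ccccc1 | intermediate
12 | lithium (S)-6-[4-(benzyloxy)-3-methoxyphenyl]-4-[(tert-butyldimethylsilyl)oxy]hex-1-en-2-olate; not isolated | COc1cc(CC[C@H](O[Si](C)(C)C(C)(C)C)CC(=C)O[Li])ccc1OCc1ccccc1 | intermediate
13 | (5S)-1-[3,4-bis(benzyloxy)-5-methoxyphenyl]-7-[4-(benzyloxy)-3-methoxyphenyl]-5-[(tert-butyldimethylsilyl)oxy]-1-hydroxyheptan-3-one, both C1 epimers | COc1cc(CC[C@H](O[Si](C)(C)C(C)(C)C)CC(=O)CC(O)c2cc(OC)c(OCc3ccccc3)c(OCc3ccccc3)c2)ccc1OCc1ccccc1 | intermediate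
14 | (5S)-1-[3,4-bis(benzyloxy)-5-methoxyphenyl]-7-[4-(benzyloxy)-3-methoxyphenyl]-5-[(tert-butyldimethylsilyl)oxy]-3-oxoheptyl methanesulfonate, both C1 epimers; not isolated | COc1cc(CC[C@H](O[Si](C)(C)C(C)(C)C)CC(=O)CC(OS(C)(=O)=O)c2cc(OC)c(OCc3ccccc3)c(OCc3ccccc3)c2)ccc1OCc1ccccc1 | intermediate
15 | (S,E)-1-[3,4-bis(benzyloxy)-5-methoxyphenyl]-7-[4-(benzyloxy)-3-methoxyphenyl]-5-[(tert-butyldimethylsilyl)oxy]hept-1-en-3-one | COc1cc(CC[C@H](O[Si](C)(C)C(C)(C)C)CC(=O)/C=C/c2cc(OC)c(OCc3ccccc3)c(OCc3ccccc3)c2)ccc1OCc1ccccc1 | intermediate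
16 | (S,E)-1-[3,4-bis(benzyloxy)-5-methoxyphenyl]-7-[4-(benzyloxy)-3-methoxyphenyl]-5-hydroxyhept-1-en-3-one | COc1cc(CC[C@H](O)CC(=O)/C=C/c2cc(OC)c(OCc3ccccc3)c(OCc3ccccc3)c2)ccc1OCc1ccccc1 | intermediate
17 | (2S,6S)-2-[3,4-bis(benzyloxy)-5-methoxyphenyl]-6-{2-[4-(benzyloxy)-3-methoxyphenyl]ethyl}tetrahydro-4H-pyran-4-one (2,6-cis) | COc1cc(CC[C@H]2CC(=O)C[C@@H](c3cc(OC)c(OCc4ccccc4)c(OCc4ccccc4)c3)O2)ccc1OCc1ccccc1 | intermediate
18 | (2S,4S,6S)-2-[3,4-bis(benzyloxy)-5-methoxyphenyl]-6-{2-[4-(benzyloxy)-3-methoxyphenyl]ethyl}tetrahydro-2H-pyran-4-ol (axial OH) | COc1cc(CC[C@H]2C[C@H](O)C[C@@H](c3cc(OC)c(OCc4ccccc4)c(OCc4ccccc4)c3)O2)ccc1OCc1ccccc1 | intermediate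
19 | (2S,4S,6S)-2-(3,4-dihydroxy-5-methoxyphenyl)-6-[2-(4-hydroxy-3-methoxyphenyl)ethyl]tetrahydro-2H-pyran-4-ol | COc1cc(CC[C@H]2C[C@H](O)C[C@@H](c3cc(O)c(O)c(OC)c3)O2)ccc1O | target

**Totals and risks**

Total step count: 13. Longest linear sequence: 12 steps (steps 1–6, then 8–13, from eugenol); step 7 is the one-step side branch.

Steps most likely to fail:

Step 8 (crossed aldol). The electron-rich aldehyde is a weak electrophile, so conversion can stall or the lithium aldolate can revert. The fallback sets out from 9: its kinetic enolate is trapped (LiN(iPr)2, Me3SiCl, THF, −78 °C) as the trimethylsilyl enol ether F1. F1 then adds to 11 in a Mukaiyama aldol reaction (BF3·OEt2, CH2Cl2, −78 °C), which is not reversible under Lewis-acid activation. Aqueous work-up removes the silyl group and the route is rejoined at 13.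

Step 11 (oxa-Michael ring closure). The electron-rich styryl ketone is a sluggish acceptor, so the closure may stop at an equilibrium mixture, or the β-hydroxy ketone may dehydrate. The fallback sets out from 7 and builds the ring by a Prins cyclisation with 11 (CF3CO2H, CH2Cl2, 0 °C). A chair oxocarbenium ion with equatorial trapping gives the all-cis 4-trifluoroacetate F2. Methanolysis (K2CO3, MeOH) gives the all-cis alcohol F3, and Dess–Martin oxidation of F3 comes back to the route at 17.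

Step 13 (global debenzylation). Over-reduction could open the ring at its benzylic C–O bond. The fallback sets out from 18 and removes the three benzyl groups without hydrogen, using BCl3 with pentamethylbenzene as benzyl-cation scavenger (CH2Cl2, −78 °C). It arrives directly at 19 and passes through no new compound (F0).

**Further compounds**

F1 | step 8 | (S)-tert-butyl({1-[4-(benzyloxy)-3-methoxyphenyl]-5-[(trimethylsilyl)oxy]hex-5-en-3-yl}oxy)dimethylsilane | COc1cc(CC[C@H](O[Si](C)(C)C(C)(C)C)CC(=C)O[Si](C)(C)C)ccc1OCc1ccccc1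
F2 | step 11 | (2S,4R,6S)-2-[3,4-bis(benzyloxy)-5-methoxyphenyl]-6-{2-[4-(benzyloxy)-3-methoxyphenyl]ethyl}tetrahydro-2H-pyran-4-yl trifluoroacetate | COc1cc(CC[C@H]2C[C@@H](OC(=O)C(F)(F)F)C[C@@H](c3cc(OC)c(OCc4ccccc4)c(OCc4ccccc4)c3)O2)ccc1OCc1ccccc1
F3 | step 11 | (2S,4R,6S)-2-[3,4-bis(benzyloxy)-5-methoxyphenyl]-6-{2-[4-(benzyloxy)-3-methoxyphenyl]ethyl}tetrahydro-2H-pyran-4-ol (all-cis) | COc1cc(CC[C@H]2C[C@@H](O)C[C@@H](c3cc(OC)c(OCc4ccccc4)c(OCc4ccccc4)c3)O2)ccc1OCc1ccccc1
F0 | step 13 | none | none
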